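Ring A is traced back to two pieces: a 3-siloxycyclobut-2-enone that already carries the enantiopure, masked ring B on its C4 methylene, and a geranyl-substituted silyl ynol ether. In one thermal operation (step 13) the cyclobutenone opens to a siloxy vinylketene, takes up the alkyne and closes to the benzene ring. The step exploits the alternation in ring A of the three oxygen-bearing carbons (C2, C4, C6) with the geranyl carbon C3, the bridge carbon C5 and C1, which is left unsubstituted for the later butyrylation. The single stereocentre, the quaternary carbon of ring B, is set beforehand by palladium-catalysed asymmetric dearomative geranylation.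

Key step: step 13

Remark on the chemistry: the enantiomer of the bisphosphine ligand in step 5 that gives the (R)-configured quaternary carbon is chosen by trial.
Remark on names: geranyl = (2E)-3,7-dimethylocta-2,6-dien-1-yl; B* = (3R)-5-acetyl-3-geranyl-2,4-dimethoxy-3-methyl-6-oxocyclohexa-1,4-dien-1-yl (the masked ring B); enol tautomers are named as drawn in the SMILES.

Step 1
Reactants: 1 acryloyl chloride; 2 2-(trimethylsilyl)ethanol
Product: 3 2-(trimethylsilyl)ethyl acrylate
Conditions: Et3N, DMAP (cat.), CH2Cl2, 0 °C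
Reagents that add atoms: none
Why: O-acylation of a primary alcohol by an acid chloride (esterification) should give an acrylate whose ester is inert to zerovalent palladium in step 5 yet cleaved by fluoride in step 7.

Step 2
Reactants: 4 2-methylphloroglucinol
Product: 5 1-(2,4,6-trihydroxy-3-methylphenyl)ethan-1-one
Conditions: AcCl (1.05 equiv), AlCl3 (3 equiv), PhNO2, rt → 50 °C; then ice/aq. HCl
Reagents that add atoms: acetyl chloride, CC(Cl)=O
Why: Friedel–Crafts acylation of the electron-rich triol at one of its two equivalent free ring carbons, the product being deactivated as its aluminium chelate so that a single acetyl group should enter.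

Step 3
Reactants: 5 1-(2,4,6-trihydroxy-3-methylphenyl)ethan-1-one; 3 2-(trimethylsilyl)ethyl acrylate
Product: 6 2-(trimethylsilyl)ethyl 3-(3-acetyl-2,4,6-trihydroxy-5-methylphenyl)propanoate
Conditions: K2CO3 (0.3 equiv), DMF, 50 °C
Reagents that add atoms: none
Why: Base-catalysed Michael addition of the phenoxide through its only unsubstituted ring carbon, the counterpart of the C-cyanoethylation of phloroglucinols, should install the three-carbon chain because adducts formed at oxygen revert under the basic conditions.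

Step 4
Reactants: 7 geraniol
Product: 8 geranyl methyl carbonate
Conditions: ClCO2Me, pyridine, CH2Cl2, 0 °C
Reagents that add atoms: methyl chloroformate, COC(Cl)=O
Why: Acylation of the allylic alcohol with a chloroformate should give the carbonate needed for ionisation by zerovalent palladium without touching the (E)-alkene.

Step 5
Reactants: 6 2-(trimethylsilyl)ethyl 3-(3-acetyl-2,4,6-trihydroxy-5-methylphenyl)propanoate; 8 geranyl methyl carbonate
Product: 9 2-(trimethylsilyl)ethyl 3-[(3R)-5-acetyl-3-geranyl-2,4-dihydroxy-3-methyl-6-oxocyclohexa-1,4-dien-1-yl]propanoate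
Conditions: Pd2(dba)3·CHCl3 (2.5 mol%), trans-DACH-phenyl bisphosphine ligand (7.5 mol%, the enantiomer that delivers the (3R) product), CH2Cl2, 0 °C → rt
Reagents that add atoms: none
Why: In this Tsuji–Trost asymmetric allylic alkylation with dearomatisation the π-geranyl palladium complex formed from 8 should be attacked at its unhindered CH2 terminus by the methyl-bearing ring carbon, the less hindered of the two substituted non-acylated ring carbons (O-geranyl ethers re-ionise), and the chiral bisphosphine differentiates the two faces of the phenoxide so that the quaternary stereocentre is set under catalyst control.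

Step 6
Reactants: 9 2-(trimethylsilyl)ethyl 3-[(3R)-5-acetyl-3-geranyl-2,4-dihydroxy-3-methyl-6-oxocyclohexa-1,4-dien-1-yl]propanoate
Product: 10 2-(trimethylsilyl)ethyl 3-B*-propanoate
Conditions: TMSCHN2 (3 equiv), MeOH–toluene (1:4), 0 °C → rt
Reagents that add atoms: (trimethylsilyl)diazomethane, C[Si](C)(C)C=[N+]=[N-]
Why: O-methylation of the two strongly acidic enols by the diazoalkane should mask ring B as the cross-conjugated bis(methyl enol ether) without touching ester, ketone or alkenes, and any regioisomeric enol ether formed alongside would converge on the same trione in step 16.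

Step 7
Reactants: 10 2-(trimethylsilyl)ethyl 3-B*-propanoate
Product: 11 3-B*-propanoic acid
Conditions: TBAF (1.5 equiv), THF, 0 °C → rt; then cold dilute HCl
Reagents that add atoms: none
Why: Fluoride attack on silicon triggers β-elimination of the 2-(trimethylsilyl)ethyl ester, which should free the carboxylic acid under conditions that leave the methyl enol ethers, the dienone and the geranyl alkenes intact.

Step 8
Reactants: 12 (trimethylsilyl)acetylene
Product: 15 triisopropyl{[(trimethylsilyl)ethynyl]oxy}silane, via lithium (trimethylsilyl)acetylide 13 (not isolated), via lithium 2-(trimethylsilyl)ethynolate 14 (not isolated)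
Conditions: LiN(SiMe3)2, THF, −78 °C; t-BuOOLi [t-BuOOH + LiN(SiMe3)2], −78 → 0 °C; TIPSOTf, −78 °C → rt
Reagents that add atoms: tert-butyl hydroperoxide, CC(C)(C)OO; triisopropylsilyl triflate, CC(C)[Si](OS(=O)(=O)C(F)(F)F)(C(C)C)C(C)C
Why: Oxidation of the lithium acetylide by t-BuOOLi (electrophilic oxygen transfer) gives the lithium ynolate, and the bulky silyl triflate should be taken up at oxygen, as with alkyl-substituted ynolates, to give the silyl ynol ether.

Step 9
Reactants: 15 triisopropyl{[(trimethylsilyl)ethynyl]oxy}silane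
Product: 16 (ethynyloxy)triisopropylsilane
Conditions: K2CO3 (0.1 equiv), MeOH, 0 °C
Reagents that add atoms: none
Why: Methoxide-catalysed protodesilylation of the alkynyl–SiMe3 bond should free the terminal ynol ether while the hindered O–Si(i-Pr)3 bond survives the brief exposure at 0 °C.

Step 10
Reactants: 11 3-B*-propanoic acid; 16 (ethynyloxy)triisopropylsilane
Product: 19 4-(B*-methyl)-3-[(triisopropylsilyl)oxy]cyclobut-2-en-1-one (both epimers at C4), via acid chloride 17 (not isolated), via alkylketene 18 (not isolated)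
Conditions: 1-chloro-N,N,2-trimethylprop-1-en-1-amine (1.1 equiv), CH2Cl2, 0 °C → rt; then slow addition to 16 (3 equiv), Et3N (1.5 equiv), CH2Cl2, 0 °C → rt
Reagents that add atoms: none
Why: The α-chloroenamine makes the acid chloride under neutral conditions, Et3N dehydrochlorinates it to the monoalkylketene, and [2+2] cycloaddition with the ynol ether, whose unsubstituted carbon bonds to the ketene carbonyl carbon as in the reactions of ketenes with ethoxyacetylene, should give the 3-siloxy-4-substituted cyclobutenone, its new stereocentre at C4 forming without control and being erased in step 13.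

Step 11
Reactants: 20 geranyl bromide; 21 ethynylmagnesium bromide
Product: 22 (4E)-5,9-dimethyldeca-4,8-dien-1-yne
Conditions: CuCl (5 mol%), THF, 0 → 50 °C
Reagents that add atoms: none
Why: Copper-catalysed SN2 coupling of an alkynyl Grignard reagent with a primary allylic bromide should give the skipped enyne with the (E)-alkene retained.

Step 12
Reactants: 22 (4E)-5,9-dimethyldeca-4,8-dien-1-yne
Product: 25 triisopropyl{[(4E)-5,9-dimethyldeca-4,8-dien-1-yn-1-yl]oxy}silane, via lithium acetylide 23 (not isolated), via lithium ynolate 24 (not isolated)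
Conditions: LiN(SiMe3)2, THF, −78 °C; t-BuOOLi [t-BuOOH + LiN(SiMe3)2], −78 → 0 °C; TIPSOTf, −78 °C → rt
Reagents that add atoms: tert-butyl hydroperoxide, CC(C)(C)OO; triisopropylsilyl triflate, CC(C)[Si](OS(=O)(=O)C(F)(F)F)(C(C)C)C(C)C
Why: The same acetylide oxidation and O-silylation sequence as in step 8 should apply, the amide base removing only the acetylenic proton of the skipped enyne.

Step 13
Reactants: 19 4-(B*-methyl)-3-[(triisopropylsilyl)oxy]cyclobut-2-en-1-one; 25 triisopropyl{[(4E)-5,9-dimethyldeca-4,8-dien-1-yn-1-yl]oxy}silane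
Product: 30 2-geranyl-6-(B*-methyl)-3,5-bis[(triisopropylsilyl)oxy]phenol, via siloxy vinylketene 26 (not isolated), via 4-vinylcyclobutenone 27 (not isolated), via dienylketene 28 (not isolated), via cyclohexa-2,4-dienone 29 (not isolated)
Conditions: 25 (2 equiv), toluene, 80 → 110 °C, Ar
Reagents that add atoms: none
Why: Heating should open 19 by 4π electrocyclic cleavage of its C1–C4 bond to the siloxy vinylketene 26, which adds to the electron-rich ynol ether in a [2+2] cycloaddition to give the 4-vinylcyclobutenone 27; a second 4π opening gives the dienylketene 28, and ring A is closed by thermal 6π electrocyclisation between the ketene carbon and the diene terminus, after which the cyclohexadienone 29 tautomerises to the phenol. The closest known reaction is the Danheiser benzannulation of cyclobutenones with siloxyalkynes, applied here to a 3-siloxycyclobutenone so that all three ring oxygens of a phloroglucinol are delivered. No stereocentre is created: the C4 epimers of 19 converge on one arene and the quaternary carbon of ring B is remote and untouched. The selectivity required is the regiochemistry of the ketene–alkyne cycloaddition, and the polarisation of the ynol ether secures it, since its geranyl-bearing carbon is the nucleophilic one and bonds to the ketene carbonyl carbon; geranyl therefore sits next to the newly formed hydroxyl (former carbonyl carbon, C4 of ring A) with the alkyne-derived siloxy group on its other side, and the bridge methylene flanks the same hydroxyl from C5. The neutral thermal conditions should be tolerated by the masked trione and by both skipped dienes.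

Step 14
Reactants: 30 2-geranyl-6-(B*-methyl)-3,5-bis[(triisopropylsilyl)oxy]phenol
Product: 31 2-geranyl-6-(B*-methyl)benzene-1,3,5-triol
Conditions: TBAF (2.2 equiv), AcOH (2.2 equiv), THF, 0 °C, Ar
Reagents that add atoms: none
Why: Fluoride cleaves the two aryl silyl ethers, and the acetic acid buffer protonates the phenoxides at once, which should spare the methyl enol ethers and keep the electron-rich triol from base-promoted oxidation.

Step 15
Reactants: 31 2-geranyl-6-(B*-methyl)benzene-1,3,5-triol; 32 butyryl chloride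
Product: 34 1-[3-(B*-methyl)-5-geranyl-2,4,6-trihydroxyphenyl]butan-1-one, via tris(chloromagnesium) phenolate 33 (not isolated)
Conditions: t-BuMgCl (3.0 equiv), THF, −78 → 0 °C; solvent change to toluene; 32 (1.1 equiv), 0 °C → rt; then cold dilute HCl
Reagents that add atoms: none
Why: In this ortho-specific C-acylation of a magnesium phenolate the acid chloride coordinated to magnesium on a flanking oxygen should be delivered to the only unsubstituted ring carbon, free of the strong acids that would cyclise the geranyl groups, the three phenols being deprotonated by the hindered Grignard base before it can attack ring B.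

Step 16
Reactants: 34 1-[3-(B*-methyl)-5-geranyl-2,4,6-trihydroxyphenyl]butan-1-one
Product: 35 1-[3-{[(3R)-5-acetyl-3-geranyl-2,4-dihydroxy-3-methyl-6-oxocyclohexa-1,4-dien-1-yl]methyl}-5-geranyl-2,4,6-trihydroxyphenyl]butan-1-one (CNP0209203.1)
Conditions: 1 M aq. HCl–THF (1:3), rt, Ar
Reagents that add atoms: water, O
Why: Mild acid hydrolysis of the two vinylogous methyl esters (addition of water, loss of methanol) should unmask the β-triketone of ring B at a dilution and temperature at which the geranyl groups next to free phenols do not cyclise.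

Compound list
1 | acryloyl chloride | C=CC(Cl)=O | starting material
2 | 2-(trimethylsilyl)ethanol | C[Si](C)(C)CCO | starting material
3 | 2-(trimethylsilyl)ethyl acrylate | C=CC(=O)OCC[Si](C)(C)C | intermediate
4 | 2-methylphloroglucinol (2-methylbenzene-1,3,5-triol) | Cc1c(O)cc(O)cc1O | starting material
5 | 1-(2,4,6-trihydroxy-3-methylphenyl)ethan-1-one | CC(=O)c1c(O)c(C)c(O)cc1O | intermediate
6 | 2-(trimethylsilyl)ethyl 3-(3-acetyl-2,4,6-trihydroxy-5-methylphenyl)propanoate | CC(=O)c1c(O)c(C)c(O)c(CCC(=O)OCC[Si](C)(C)C)c1O | intermediate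
7 | geraniol, (2E)-3,7-dimethylocta-2,6-dien-1-ol | OC/C=C(\C)CCC=C(C)C | starting material
8 | geranyl methyl carbonate | COC(=O)OC/C=C(\C)CCC=C(C)C | intermediate
9 | 2-(trimethylsilyl)ethyl 3-[(3R)-5-acetyl-3-geranyl-2,4-dihydroxy-3-methyl-6-oxocyclohexa-1,4-dien-1-yl]propanoate | C[Si](C)(C)CCOC(=O)CCC1=C(O)[C@@](C)(C/C=C(\C)CCC=C(C)C)C(O)=C(C(C)=O)C1=O | intermediate
10 | 2-(trimethylsilyl)ethyl 3-B*-propanoate, the bis(methyl enol ether) of 9 | C[Si](C)(C)CCOC(=O)CCC1=C(OC)[C@@](C)(C/C=C(\C)CCC=C(C)C)C(OC)=C(C(C)=O)C1=O | intermediate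
11 | 3-B*-propanoic acid | OC(=O)CCC1=C(OC)[C@@](C)(C/C=C(\C)CCC=C(C)C)C(OC)=C(C(C)=O)C1=O | intermediate
12 | (trimethylsilyl)acetylene | C[Si](C)(C)C#C | starting material
13 | lithium (trimethylsilyl)acetylide (not isolated) | [Li+].[C-]#C[Si](C)(C)C | intermediate
14 | lithium 2-(trimethylsilyl)ethynolate (not isolated) | [Li+].[O-]C#C[Si](C)(C)C | intermediate
15 | triisopropyl{[(trimethylsilyl)ethynyl]oxy}silane | C[Si](C)(C)C#CO[Si](C(C)C)(C(C)C)C(C)C | intermediate
16 | (ethynyloxy)triisopropylsilane, (triisopropylsiloxy)acetylene | C#CO[Si](C(C)C)(C(C)C)C(C)C | intermediate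
17 | 3-B*-propanoyl chloride (not isolated) | ClC(=O)CCC1=C(OC)[C@@](C)(C/C=C(\C)CCC=C(C)C)C(OC)=C(C(C)=O)C1=O | intermediate
18 | 3-B*-prop-1-en-1-one, the monoalkylketene (not isolated) | O=C=CCC1=C(OC)[C@@](C)(C/C=C(\C)CCC=C(C)C)C(OC)=C(C(C)=O)C1=O | intermediate
19 | 4-(B*-methyl)-3-[(triisopropylsilyl)oxy]cyclobut-2-en-1-one, both epimers at C4 | O=C1C=C(O[Si](C(C)C)(C(C)C)C(C)C)C1CC2=C(OC)[C@@](C)(C/C=C(\C)CCC=C(C)C)C(OC)=C(C(C)=O)C2=O | intermediate
20 | geranyl bromide, (2E)-1-bromo-3,7-dimethylocta-2,6-diene | BrC/C=C(\C)CCC=C(C)C | starting material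
21 | ethynylmagnesium bromide | C#C[Mg]Br | starting material
22 | (4E)-5,9-dimethyldeca-4,8-dien-1-yne | C#CC/C=C(\C)CCC=C(C)C | intermediate
23 | lithium (4E)-5,9-dimethyldeca-4,8-dien-1-yn-1-ide (not isolated) | [Li+].[C-]#CC/C=C(\C)CCC=C(C)C | intermediate
24 | lithium (4E)-5,9-dimethyldeca-4,8-dien-1-yn-1-olate (not isolated) | [Li+].[O-]C#CC/C=C(\C)CCC=C(C)C | intermediate
25 | triisopropyl{[(4E)-5,9-dimethyldeca-4,8-dien-1-yn-1-yl]oxy}silane, the geranyl siloxyalkyne | CC(C)[Si](C(C)C)(C(C)C)OC#CC/C=C(\C)CCC=C(C)C | intermediate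
26 | 5-B*-3-[(triisopropylsilyl)oxy]penta-1,3-dien-1-one, siloxy vinylketene (not isolated) | O=C=CC(O[Si](C(C)C)(C(C)C)C(C)C)=CCC1=C(OC)[C@@](C)(C/C=C(\C)CCC=C(C)C)C(OC)=C(C(C)=O)C1=O | intermediate
27 | 2-geranyl-3-[(triisopropylsilyl)oxy]-4-{3-B*-1-[(triisopropylsilyl)oxy]prop-1-en-1-yl}cyclobut-2-en-1-one (not isolated) | O=C1C(C/C=C(\C)CCC=C(C)C)=C(O[Si](C(C)C)(C(C)C)C(C)C)C1C(O[Si](C(C)C)(C(C)C)C(C)C)=CCC2=C(OC)[C@@](C)(C/C=C(\C)CCC=C(C)C)C(OC)=C(C(C)=O)C2=O | intermediate
28 | 7-B*-2-geranyl-3,5-bis[(triisopropylsilyl)oxy]hepta-1,3,5-trien-1-one, dienylketene (not isolated) | O=C=C(C/C=C(\C)CCC=C(C)C)C(O[Si](C(C)C)(C(C)C)C(C)C)=CC(O[Si](C(C)C)(C(C)C)C(C)C)=CCC1=C(OC)[C@@](C)(C/C=C(\C)CCC=C(C)C)C(OC)=C(C(C)=O)C1=O | intermediate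
29 | 6-(B*-methyl)-2-geranyl-3,5-bis[(triisopropylsilyl)oxy]cyclohexa-2,4-dien-1-one (not isolated) | O=C1C(C/C=C(\C)CCC=C(C)C)=C(O[Si](C(C)C)(C(C)C)C(C)C)C=C(O[Si](C(C)C)(C(C)C)C(C)C)C1CC2=C(OC)[C@@](C)(C/C=C(\C)CCC=C(C)C)C(OC)=C(C(C)=O)C2=O | intermediate
30 | 2-geranyl-6-(B*-methyl)-3,5-bis[(triisopropylsilyl)oxy]phenol | Oc1c(C/C=C(\C)CCC=C(C)C)c(O[Si](C(C)C)(C(C)C)C(C)C)cc(O[Si](C(C)C)(C(C)C)C(C)C)c1CC2=C(OC)[C@@](C)(C/C=C(\C)CCC=C(C)C)C(OC)=C(C(C)=O)C2=O | intermediate
31 | 2-geranyl-6-(B*-methyl)benzene-1,3,5-triol | Oc1c(C/C=C(\C)CCC=C(C)C)c(O)cc(O)c1CC2=C(OC)[C@@](C)(C/C=C(\C)CCC=C(C)C)C(OC)=C(C(C)=O)C2=O | intermediate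
32 | butyryl chloride | CCCC(Cl)=O | starting material
33 | tris(chloromagnesium) phenolate of 31 (not isolated) | Cl[Mg]Oc1c(C/C=C(\C)CCC=C(C)C)c(O[Mg]Cl)cc(O[Mg]Cl)c1CC2=C(OC)[C@@](C)(C/C=C(\C)CCC=C(C)C)C(OC)=C(C(C)=O)C2=O | intermediate
34 | 1-[3-(B*-methyl)-5-geranyl-2,4,6-trihydroxyphenyl]butan-1-one | CCCC(=O)c1c(O)c(C/C=C(\C)CCC=C(C)C)c(O)c(CC2=C(OC)[C@@](C)(C/C=C(\C)CCC=C(C)C)C(OC)=C(C(C)=O)C2=O)c1O | intermediate
35 | 1-[3-{[(3R)-5-acetyl-3-geranyl-2,4-dihydroxy-3-methyl-6-oxocyclohexa-1,4-dien-1-yl]methyl}-5-geranyl-2,4,6-trihydroxyphenyl]butan-1-one, CNP0209203.1 | CCCC(=O)c1c(O)c(C/C=C(\C)CCC=C(C)C)c(O)c(CC2=C(O)[C@@](C)(C/C=C(\C)CCC=C(C)C)C(O)=C(C(C)=O)C2=O)c1O | target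

Total step count: 16 steps.
Longest linear sequence: 10 steps (steps 2, 3, 5, 6, 7, 10, 13, 14, 15, 16, from 2-methylphloroglucinol).

Steps most likely to fail

Step 13. The electrocyclic opening of 19, or the ring closure of the dienylketene 28, whose terminus carries the bridge substituent, may be outrun by thermal consumption of the ynol ether (isomerisation to the silylketene, oligomerisation), so that the vinylketene is not captured or the 4-vinylcyclobutenone accumulates. The fallback moves the bridge substituent from C4 to C2 of the cyclobutenone, so that the vinylketene has an unsubstituted terminus, and it sets out from acid 11. The ketene 18, generated as in step 10, would be trapped with commercial ethoxyacetylene to give 3-ethoxy-4-(B*-methyl)cyclobut-2-en-1-one F1. Brief treatment with cold dilute HCl in THF should hydrolyse the strained vinylogous ethyl ester first and give the more substituted enol of the 1,3-dione, 3-hydroxy-2-(B*-methyl)cyclobut-2-en-1-one F2. TIPSOTf and Et3N would then give 2-(B*-methyl)-3-[(triisopropylsilyl)oxy]cyclobut-2-en-1-one F3. Heating F3 with alkyne 25 should give the regioisomeric bis(silyl ether) 2-geranyl-4-(B*-methyl)-3,5-bis[(triisopropylsilyl)oxy]phenol F4, in which the same three ring oxygens alternate with geranyl, bridge and hydrogen. Desilylation of F4 under the conditions of step 14 comes back to the route at triol 31.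

Step 15. Acylation of the magnesium phenolate at oxygen may outrun bond formation at the ring carbon, leaving aryl butyrates. The fallback brings the acyl carbon in at the aldehyde oxidation level and sets out from triol 31. The phenolate 33, formed as in step 15, would be treated with butanal in toluene (ortho-specific hydroxyalkylation of magnesium phenolates) to give, as its magnesium alkoxide, 2-geranyl-4-(1-hydroxybutyl)-6-(B*-methyl)benzene-1,3,5-triol F5. Without isolation, 1,1'-(azodicarbonyl)dipiperidine would oxidise the magnesium alkoxide to the ketone, which comes back to the route at 34.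

Step 5. The chiral palladium complex may discriminate poorly between the two faces of the phenoxide, and some attack at the chain-bearing ring carbon may occur. The fallback gives up catalyst control and sets out from 6. Geranyl bromide 20 with Cs2CO3 in DMF at 0 °C (classical dearomatising C-alkylation of an acylphloroglucinol) would give the racemic trione, 2-(trimethylsilyl)ethyl 3-[5-acetyl-3-geranyl-2,4-dihydroxy-3-methyl-6-oxocyclohexa-1,4-dien-1-yl]propanoate F6. Methylation as in step 6 would give the racemic bis(methyl enol ether) F7. Preparative chromatography on a chiral stationary phase would then separate the enantiomers, and the (R)-enantiomer comes back to the route at 10.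

Further compounds
F1 | step 13 | 3-ethoxy-4-(B*-methyl)cyclobut-2-en-1-one | CCOC1=CC(=O)C1CC2=C(OC)[C@@](C)(C/C=C(\C)CCC=C(C)C)C(OC)=C(C(C)=O)C2=O
F2 | step 13 | 3-hydroxy-2-(B*-methyl)cyclobut-2-en-1-one | O=C1CC(O)=C1CC2=C(OC)[C@@](C)(C/C=C(\C)CCC=C(C)C)C(OC)=C(C(C)=O)C2=O
F3 | step 13 | 2-(B*-methyl)-3-[(triisopropylsilyl)oxy]cyclobut-2-en-1-one | O=C1CC(O[Si](C(C)C)(C(C)C)C(C)C)=C1CC2=C(OC)[C@@](C)(C/C=C(\C)CCC=C(C)C)C(OC)=C(C(C)=O)C2=O
F4 | step 13 | 2-geranyl-4-(B*-methyl)-3,5-bis[(triisopropylsilyl)oxy]phenol | Oc1cc(O[Si](C(C)C)(C(C)C)C(C)C)c(CC2=C(OC)[C@@](C)(C/C=C(\C)CCC=C(C)C)C(OC)=C(C(C)=O)C2=O)c(O[Si](C(C)C)(C(C)C)C(C)C)c1C/C=C(\C)CCC=C(C)C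
F5 | step 15 | 2-geranyl-4-(1-hydroxybutyl)-6-(B*-methyl)benzene-1,3,5-triol, both epimers at the carbinol carbon | CCCC(O)c1c(O)c(C/C=C(\C)CCC=C(C)C)c(O)c(CC2=C(OC)[C@@](C)(C/C=C(\C)CCC=C(C)C)C(OC)=C(C(C)=O)C2=O)c1O
F6 | step 5 | racemic 2-(trimethylsilyl)ethyl 3-[5-acetyl-3-geranyl-2,4-dihydroxy-3-methyl-6-oxocyclohexa-1,4-dien-1-yl]propanoate | C[Si](C)(C)CCOC(=O)CCC1=C(O)C(C)(C/C=C(\C)CCC=C(C)C)C(O)=C(C(C)=O)C1=O
F7 | step 5 | racemic 2-(trimethylsilyl)ethyl 3-[5-acetyl-3-geranyl-2,4-dimethoxy-3-methyl-6-oxocyclohexa-1,4-dien-1-yl]propanoate | C[Si](C)(C)CCOC(=O)CCC1=C(OC)C(C)(C/C=C(\C)CCC=C(C)C)C(OC)=C(C(C)=O)C1=O
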